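The substrate lost in blue could not all have become target by the last reading: at 10.0 d that flask held 2 % substrate and 38 % target, so by these readings 60.0 % of the charge stood elsewhere at that time.

| flask | substrate | partner | protic impurity | remark | time |
|---|---|---|---|---|---|
| blue | 0.050 M | 0.060 M | 0.025 M | run made earlier |  |
| teal | 0.050 M | 0.030 M | 0.025 M | run made earlier |  |
| amber | 0.050 M | 0.045 M | 0.025 M | run made earlier |  |
| ochre | 0.050 M | 0.060 M | 0.050 M | run made earlier |  |
| south | 0.050 M (fed, over 10 d) | 0.0600 M | 0.0250 M | all else is in the flask from the start; the feed brings no volume worth counting | 15 d |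
| west | 0.050 M | 0.0600 M | 0.0250 M | everything together at the start | 15 d |
| north-west | 0.050 M | 0.0600 M (fed, over 10 d) | 0.0250 M | all else is in the flask from the start; the feed brings no volume worth counting | 15 d |

| run | time / d | target / % | substrate / % |
|---|---|---|---|
| blue | 0.625 | 3 | 42 |
| blue | 1.25 | 8 | 26 |
| blue | 2.50 | 17 | 15 |
| blue | 5.00 | 32 | 6 |
| blue | 10.0 | 38 | 2 |
| teal | 1.67 | 8 | 24 |
| teal | 5.00 | 17 | 10 |
| teal | 8.00 | 22 | 5 |
| teal | 12.0 | 29 | 5 |
| teal | 20.0 | 26 | 0 |
| amber | 1.67 | 7 | 19 |
| amber | 5.00 | 21 | 8 |
| amber | 8.00 | 28 | 5 |
| amber | 12.0 | 34 | 2 |
| amber | 20.0 | 39 | 0 |
| ochre | 1.25 | 7 | 28 |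
| ochre | 2.50 | 21 | 14 |
| ochre | 5.00 | 30 | 10 |
| ochre | 10.0 | 38 | 0 |
| ochre | 20.0 | 46 | 1 |

(each reading ± 2 percentage points)



- which flask leads in amount of target, in percent of the substrate charged ("all alike" within 1.5 percentage points) (south / west / north-west / all alike)
- how much target is there at the end, in percent of the substrate charged: south
- how much target is there at the end, in percent of the substrate charged: west
- how much target is there at the end, in percent of the substrate charged: north-west

But the substrate curves offered a handle. At 2.50 d I read 15 % substrate in blue and 14 % in ochre, which has twice the impurity, so at that time the impurity showed no effect on substrate within the scatter. Up to 2.50 d the reciprocal of c_substrate in blue also climbed roughly straight with time, as it does when substrate is lost by meeting substrate (second order).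

So from the blue reading at 2.50 d, with its scatter, I took τ, the time for c_substrate to fall to half of the charge on that second-order line: 0.441 d. South spreads its feed over 10 d, and that time over τ, 22.7, is the turnover count (a Damköhler number). If loss keeps pace with feed, I reckoned the standing share of substrate in south as the reciprocal of the root of that count, 21.0 % of the charge at the end of the feed. The remaining time then brings it to 6.21 %.

So in south I expected substrate to meet itself at a lower concentration than the full charge of west, with a small unconverted tail, and I put south first.

The forecast differed from me: it named west as leader, with south 37 %, west 43 % and north-west 27 %, on the ground that “its feed delays conversion”.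

    partner → second intermediate (k = 0.0430 h⁻¹)
    partner + protic impurity → quenched reagent (k = 0.420 M⁻¹ h⁻¹)
    substrate ⇌ open intermediate (K = 1.80, k = 0.0520 h⁻¹)
    substrate + open intermediate → side product (k = 0.750 M⁻¹ h⁻¹)
    open intermediate + second intermediate → target (k = 0.360 M⁻¹ h⁻¹)

The flask that led was south, with 52.5 % of target against 43.9 % in west and 25.3 % in north-west. At the end south held 36.8 % side product and west 53.6 %, both in percent of the substrate charged, where side product counts as two. The turnover count put the tail of south at 6.21 %, and south held 4.08 % substrate. The count contains no partner, so it stays 22.7 for south with 0.036 M of partner, and that flask ended with 5.68 % substrate and 35.4 % target.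

(Readings and results were computed for an exercise; scatter was added.)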